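**Direct plan and its weak points**

A direct plan would take the carbinol carbon from L-tyrosine by self-regeneration of stereocentres. Hydroxy-deamination, pivalaldehyde acetal formation, C-prenylation and silylation would give dioxolanone A1. Its enolate would be aroylated and treated in the same flask with lithiated methyl methoxyacetate to give the β-lactone/γ-lactone bicycle A2. DBU and MeI would open A2 to the silylated butenolide A3, which would then be desilylated.
Its weakest steps would be:
(a) the one-pot aroylation/aldol/double lactonisation: an untested chain of four bond formations in which O- versus C-acylation, retro-aldol and the closure of only one aldol epimer would be left to chance, giving a crude product;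
(b) the E1cB opening of the β-lactone with in situ methylation, which would be run on that crude, most advanced material and would compete with loss of CO2 from the β-lactone;
(c) the detour through a silyl ester to the aroyl chloride, two steps that would add only a leaving group.

**Plan of the new route** (furanone locants: O1, C2 quaternary, C3 aryl, C4 OMe, C5 carbonyl)

1. The retrosynthesis cuts the O1–C2 bond and the benzylic CH2–aryl bond together, in the last skeletal step. This leaves an aryl iodide and an achiral dienoic acid, which is cut at C2–C3 (Stille) and C3–C4 (Claisen).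
2. Feature used: C2 carries O1 and the arylmethyl group and is allylic to the C3=C4 enol ether. It is therefore the terminus of an allylpalladium that forms when an aryl–Pd adds to the CH2 of a 2-(methoxycarbonyl)-1,3-diene.
3. The C5 carboxylate on the other allyl terminus can close only at C2 (five-membered ring); closure at C4 would give a three-membered ring, so the regiochemistry is fixed by ring size.
4. Ring order: the aryl ring on C3 is present from the start; the lactone ring and the prenylated benzyl arene are installed together and last, and the only stereocentre is set then by the ligand on palladium.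
5. No enolate cascade, no β-lactone opening on crude late material and no silyl ester/acid chloride detour occur; after the key step only two silyl ethers are removed.

Key step: step 9

Assumption: tert-butyl methoxyacetate is treated as a catalogue compound (otherwise one step from methoxyacetyl chloride and tert-butanol).
Assumption: the sense of induction of the phosphinooxazoline ligand on this new substrate class cannot be derived from precedent; the route is written for the ligand antipode that gives 2R, and the first run shows which one that is.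

**Route**

Step 1
Reactants: 1 4-iodophenol; 2 prenyl bromide (1-bromo-3-methylbut-2-ene)
Product: 3 4-iodo-2-(3-methylbut-2-en-1-yl)phenol
Conditions: NaH (1.0 equiv), toluene, 0 °C; then 2, rt
Reagents that add atoms: none
Why: ortho-C-alkylation of the sodium phenoxide as a tight ion pair in a non-polar solvent (para position blocked by iodine, the two ortho positions equivalent) should leave the carbon–iodine bond untouched; no stereocentre.

Step 2
Reactants: 3 4-iodo-2-(3-methylbut-2-en-1-yl)phenol
Product: 4 [4-iodo-2-(3-methylbut-2-en-1-yl)phenoxy]triisopropylsilane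
Conditions: i-Pr3SiCl, imidazole, DMF, rt
Reagents that add atoms: triisopropylsilyl chloride, CC(C)[Si](Cl)(C(C)C)C(C)C
Why: Corey silylation masks the phenol so that no phenoxide competes with the carboxylate in the silver-assisted palladium step; no stereocentre.

Step 3
Reactants: 5 methyl 4-hydroxybenzoate
Product: 6 methyl 4-(triisopropylsilyloxy)benzoate
Conditions: i-Pr3SiCl, imidazole, DMF, rt
Reagents that add atoms: triisopropylsilyl chloride, CC(C)[Si](Cl)(C(C)C)C(C)C
Why: Corey silylation gives an aryl silyl ether that should survive ester enolates, triflation and acid; no stereocentre.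

Step 4
Reactants: 6 methyl 4-(triisopropylsilyloxy)benzoate; 7 tert-butyl methoxyacetate
Product: 8 tert-butyl 2-methoxy-3-oxo-3-[4-(triisopropylsilyloxy)phenyl]propanoate
Conditions: LiN(i-Pr)2 (2.2 equiv), 7 (2.2 equiv), THF, −78 °C; then 6, −78 → 0 °C; aq. NH4Cl
Reagents that add atoms: none
Why: In this crossed Claisen condensation the preformed lithium enolate of the tert-butyl ester (no self-condensation at low temperature) acylates the non-enolisable benzoate and the second equivalent stores the acidic product as its enolate; the new stereocentre is racemic and becomes planar in step 5.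

Step 5
Reactants: 8 tert-butyl 2-methoxy-3-oxo-3-[4-(triisopropylsilyloxy)phenyl]propanoate
Product: 9 tert-butyl (2E)-2-methoxy-3-[4-(triisopropylsilyloxy)phenyl]-3-(trifluoromethylsulfonyloxy)prop-2-enoate
Conditions: NaH, Et2O, 0 °C; then Tf2O, −78 → 0 °C
Reagents that add atoms: trifluoromethanesulfonic anhydride, O=S(=O)(OS(=O)(=O)C(F)(F)F)C(F)(F)F
Why: O-sulfonylation of the chelated, U-shaped sodium enolate (enolate oxygen and ester carbonyl held cis) should put the triflate cis to CO2t-Bu, the geometry that later places the carboxyl group within reach of the allyl terminus.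

Step 6
Reactants: 10 methyl propiolate
Product: 11 methyl 2-(tributylstannyl)prop-2-enoate
Conditions: Bu3SnH, Pd(PPh3)4 (1 mol%), THF, 0 °C → rt
Reagents that add atoms: tributyltin hydride, CCCC[SnH](CCCC)CCCC
Why: Palladium-catalysed syn-hydrostannation of a terminal ynoate delivers tin to the carbon α to the ester and hydride to the terminal carbon.

Step 7
Reactants: 9 tert-butyl (2E)-2-methoxy-3-[4-(triisopropylsilyloxy)phenyl]-3-(trifluoromethylsulfonyloxy)prop-2-enoate; 11 methyl 2-(tributylstannyl)prop-2-enoate
Product: 12 1-tert-butyl 5-methyl (2E)-2-methoxy-4-methylidene-3-[4-(triisopropylsilyloxy)phenyl]pent-2-enedioate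
Conditions: Pd2(dba)3 (2.5 mol%), AsPh3 (20 mol%), CuI (20 mol%), LiCl (3 equiv), NMP, 50 °C
Reagents that add atoms: none
Why: Stille coupling of the vinylogous acyl triflate should proceed with retention of the double-bond geometry; CuI speeds the tin-to-palladium transfer at this crowded centre and suppresses cine substitution, and no fluoride is used, so the silyl ether stays.

Step 8
Reactants: 12 1-tert-butyl 5-methyl (2E)-2-methoxy-4-methylidene-3-[4-(triisopropylsilyloxy)phenyl]pent-2-enedioate
Product: 13 (2E)-2-methoxy-4-(methoxycarbonyl)-3-[4-(triisopropylsilyloxy)phenyl]penta-2,4-dienoic acid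
Conditions: CF3CO2H, CH2Cl2 (1:4), 0 °C
Reagents that add atoms: none
Why: Acidolysis of the tert-butyl ester by alkyl–oxygen cleavage (loss of 2-methylpropene) frees the acid, while the methyl ester, the aryl silyl ether and the diene (deactivated towards protonation by an ester at each end) should stay intact.

Step 9
Reactants: 13 (2E)-2-methoxy-4-(methoxycarbonyl)-3-[4-(triisopropylsilyloxy)phenyl]penta-2,4-dienoic acid; 4 [4-iodo-2-(3-methylbut-2-en-1-yl)phenoxy]triisopropylsilane
Product: 16 methyl (2R)-4-methoxy-2-{[3-(3-methylbut-2-en-1-yl)-4-(triisopropylsilyloxy)phenyl]methyl}-5-oxo-3-[4-(triisopropylsilyloxy)phenyl]-2,5-dihydrofuran-2-carboxylate, via arylpalladium iodide 14 (not isolated), via palladalactone 15 (not isolated)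
Conditions: Pd2(dba)3 (2.5 mol%), t-Bu-PHOX (6 mol%; the enantiomer that delivers (2R)-16), Ag2CO3 (1.1 equiv), MeCN, 60 °C
Reagents that add atoms: none
Why: Proposed new method: oxidative addition of 4 to the zerovalent palladium–phosphinooxazoline complex gives 14; Ag2CO3 removes iodide and deprotonates 13, the carboxylate binds the cationic divalent palladium and directs a Heck-type insertion of the only accessible alkene (the CH2 terminus; the other double bond is tetrasubstituted), so that the aryl group ends on CH2 and palladium on the ester-bearing carbon in the six-membered C,O-palladacycle 15 (η1 form of an allylpalladium carboxylate), from which C–O bond formation (reductive elimination at the allylic carbon, or ionisation to the η3-allyl cation and return of the carboxylate) should release 16 and zerovalent palladium. The closest known reaction types are the palladium-catalysed coupling–cyclisation of 2,3-allenoic acids with aryl iodides, which passes through the same kind of allylpalladium carboxylate and closes it to a butenolide with a fully substituted C–O carbon, and the Heck insertion/allylic substitution sequence (heteroannulation) of 1,3-dienes. The lactone ring closes by O1–C2 bond formation in a five-membered mode that takes in all three allyl carbons; closure at the other allyl terminus (the methoxy-bearing carbon) would give an α-lactone and is excluded, which removes the regiochemical ambiguity of this allyl system. The only new stereocentre, C2, is controlled by the chiral P,N ligand: the palladium-bearing carbon is α to an ester, so its two faces can exchange through the O-bound enolate and η3-allyl forms, and the ligand can select either in the insertion or in the C–O bond-forming event. The step needs C–O closure to be faster than β-hydride elimination from the new benzylic CH2 (the ordinary Heck outcome) and than conjugate addition of the carboxylate to the acrylate; the chelating ligand together with the bound carboxylate leaves no free cis site on palladium in 15, and the silver salt keeps the reaction on the cationic pathway.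

Step 10
Reactants: 16 methyl (2R)-4-methoxy-2-{[3-(3-methylbut-2-en-1-yl)-4-(triisopropylsilyloxy)phenyl]methyl}-5-oxo-3-[4-(triisopropylsilyloxy)phenyl]-2,5-dihydrofuran-2-carboxylate
Product: 17 methyl (2R)-2-[4-hydroxy-3-(3-methylbut-2-en-1-yl)benzyl]-3-(4-hydroxyphenyl)-4-methoxy-5-oxo-2,5-dihydrofuran-2-carboxylate
Conditions: Bu4NF, AcOH, THF, 0 °C
Reagents that add atoms: none
Why: Fluoride cleaves both aryl Si–O bonds while acetic acid buffers the phenoxides, so that lactone, ester and the prenylphenol (no cyclisation to a chroman) should be untouched; the quaternary (R) centre is not involved.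

**Compound list**

1 | 4-iodophenol | Oc1ccc(I)cc1 | starting material
2 | prenyl bromide (1-bromo-3-methylbut-2-ene) | CC(C)=CCBr | starting material
3 | 4-iodo-2-(3-methylbut-2-en-1-yl)phenol | CC(C)=CCc1cc(I)ccc1O | intermediate
4 | [4-iodo-2-(3-methylbut-2-en-1-yl)phenoxy]triisopropylsilane | CC(C)=CCc1cc(I)ccc1O[Si](C(C)C)(C(C)C)C(C)C | intermediate
5 | methyl 4-hydroxybenzoate | COC(=O)c1ccc(O)cc1 | starting material
6 | methyl 4-(triisopropylsilyloxy)benzoate | COC(=O)c1ccc(O[Si](C(C)C)(C(C)C)C(C)C)cc1 | intermediate
7 | tert-butyl methoxyacetate | COCC(=O)OC(C)(C)C | starting material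
8 | tert-butyl 2-methoxy-3-oxo-3-[4-(triisopropylsilyloxy)phenyl]propanoate (racemic) | COC(C(=O)OC(C)(C)C)C(=O)c1ccc(O[Si](C(C)C)(C(C)C)C(C)C)cc1 | intermediate
9 | tert-butyl (2E)-2-methoxy-3-[4-(triisopropylsilyloxy)phenyl]-3-(trifluoromethylsulfonyloxy)prop-2-enoate (triflate cis to the ester) | CO/C(C(=O)OC(C)(C)C)=C(/OS(=O)(=O)C(F)(F)F)c1ccc(O[Si](C(C)C)(C(C)C)C(C)C)cc1 | intermediate
10 | methyl propiolate (methyl prop-2-ynoate) | C#CC(=O)OC | starting material
11 | methyl 2-(tributylstannyl)prop-2-enoate | C=C(C(=O)OC)[Sn](CCCC)(CCCC)CCCC | intermediate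
12 | 1-tert-butyl 5-methyl (2E)-2-methoxy-4-methylidene-3-[4-(triisopropylsilyloxy)phenyl]pent-2-enedioate | CO/C(C(=O)OC(C)(C)C)=C(/C(=C)C(=O)OC)c1ccc(O[Si](C(C)C)(C(C)C)C(C)C)cc1 | intermediate
13 | (2E)-2-methoxy-4-(methoxycarbonyl)-3-[4-(triisopropylsilyloxy)phenyl]penta-2,4-dienoic acid | CO/C(C(=O)O)=C(/C(=C)C(=O)OC)c1ccc(O[Si](C(C)C)(C(C)C)C(C)C)cc1 | intermediate
14 | [3-(3-methylbut-2-en-1-yl)-4-(triisopropylsilyloxy)phenyl]palladium iodide (divalent palladium; phosphinooxazoline ligand omitted) | CC(C)=CCc1cc([Pd]I)ccc1O[Si](C(C)C)(C(C)C)C(C)C | intermediate (not isolated)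
15 | six-membered C,O-palladacycle: divalent palladium bound to the ester-bearing carbon (future C2) and to the carboxylate oxygen, η1 form of the allylpalladium carboxylate (ligand omitted; drawn for C–O bond formation with retention) | COC(=O)[C@]1(Cc2ccc(O[Si](C(C)C)(C(C)C)C(C)C)c(CC=C(C)C)c2)[Pd]OC(=O)C(OC)=C1c1ccc(O[Si](C(C)C)(C(C)C)C(C)C)cc1 | intermediate (not isolated)
16 | methyl (2R)-4-methoxy-2-{[3-(3-methylbut-2-en-1-yl)-4-(triisopropylsilyloxy)phenyl]methyl}-5-oxo-3-[4-(triisopropylsilyloxy)phenyl]-2,5-dihydrofuran-2-carboxylate | COC(=O)[C@]1(Cc2ccc(O[Si](C(C)C)(C(C)C)C(C)C)c(CC=C(C)C)c2)OC(=O)C(OC)=C1c1ccc(O[Si](C(C)C)(C(C)C)C(C)C)cc1 | intermediate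
17 | methyl (2R)-2-[4-hydroxy-3-(3-methylbut-2-en-1-yl)benzyl]-3-(4-hydroxyphenyl)-4-methoxy-5-oxo-2,5-dihydrofuran-2-carboxylate | COC(=O)[C@]1(Cc2ccc(O)c(CC=C(C)C)c2)OC(=O)C(OC)=C1c1ccc(O)cc1 | target

**Step count**

Total step count: 10. Longest linear sequence: 7 steps (steps 3, 4, 5, 7, 8, 9, 10).

**Steps most likely to fail**

1. Step 9 (proposed new method). β-Hydride elimination from the benzylic CH2 (ordinary Heck arylation) or 6-endo conjugate addition of the carboxylate may outrun the C–O closure at the quaternary carbon, and the ligand may discriminate the two faces poorly. The fallback uses known reactions only, sets out from 4 and 6 and returns at 16.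
   - Iodine–magnesium exchange of 4 (i-PrMgCl·LiCl, THF, −20 °C) and formylation with DMF would give 3-(3-methylbut-2-en-1-yl)-4-(triisopropylsilyloxy)benzaldehyde F1.
   - NaBH4 would reduce it to [3-(3-methylbut-2-en-1-yl)-4-(triisopropylsilyloxy)phenyl]methanol F2, and CBr4/PPh3 would convert this into [4-(bromomethyl)-2-(3-methylbut-2-en-1-yl)phenoxy]triisopropylsilane F3.
   - Crossed Claisen condensation of 6 with lithiated methyl acetate would give methyl 3-oxo-3-[4-(triisopropylsilyloxy)phenyl]propanoate F4.
   - Alkylation of F4 with F3 (K2CO3, acetone) would give racemic methyl 2-{[3-(3-methylbut-2-en-1-yl)-4-(triisopropylsilyloxy)phenyl]methyl}-3-oxo-3-[4-(triisopropylsilyloxy)phenyl]propanoate F5.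
   - Enantioselective α-hydroxylation of this β-keto ester (cumene hydroperoxide, cinchona-alkaloid-derived ammonium phase-transfer catalyst, toluene/aq. K2HPO4) should set the tertiary carbinol in methyl (2R)-2-hydroxy-2-{[3-(3-methylbut-2-en-1-yl)-4-(triisopropylsilyloxy)phenyl]methyl}-3-oxo-3-[4-(triisopropylsilyloxy)phenyl]propanoate F6.
   - Acylation with methoxyacetyl chloride (pyridine, DMAP) would give methyl (2R)-2-(methoxyacetoxy)-2-{[3-(3-methylbut-2-en-1-yl)-4-(triisopropylsilyloxy)phenyl]methyl}-3-oxo-3-[4-(triisopropylsilyloxy)phenyl]propanoate F7.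
   - DBU in MeCN would close the butenolide by intramolecular aldol condensation (ester enolate onto the aryl ketone, then loss of water) to give 16.

2. Step 7. Transfer of the acrylate group from tin to the crowded, tetrasubstituted vinylpalladium may be too slow, so that cine substitution, protodestannylation or homocoupling of 11 take over. The fallback sets out from 9 and returns at 12.
   - Palladium-catalysed coupling of 9 with the Reformatsky reagent BrZnCH2CO2Me (Pd2(dba)3, XPhos, THF, 50 °C) would give 1-tert-butyl 5-methyl (2Z)-2-methoxy-3-[4-(triisopropylsilyloxy)phenyl]pent-2-enedioate F8.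
   - Its doubly activated CH2 would be aminomethylated with dimethylmethylideneammonium iodide and Et3N to the Mannich base 1-tert-butyl 5-methyl (2Z)-4-[(dimethylamino)methyl]-2-methoxy-3-[4-(triisopropylsilyloxy)phenyl]pent-2-enedioate F9.
   - Quaternisation with MeI and elimination with NaHCO3 would give the methylidene compound 12.

3. Step 1. O-Alkylation and double alkylation of the ambident phenoxide may dominate over single ortho-C-alkylation. The fallback sets out from 1 and returns at 3.
   - O-Allylation of 1 (allyl bromide, K2CO3, acetone) would give 1-iodo-4-(prop-2-en-1-yloxy)benzene F10.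
   - Thermal aromatic Claisen rearrangement (N,N-diethylaniline, 200 °C) would give 4-iodo-2-(prop-2-en-1-yl)phenol F11 with the allyl group ortho only.
   - Cross-metathesis with 2-methylbut-2-ene (second-generation Grubbs catalyst, CH2Cl2, 40 °C) would turn the allyl group into the prenyl group of 3.

**Further compounds**

F1 | step 9 | 3-(3-methylbut-2-en-1-yl)-4-(triisopropylsilyloxy)benzaldehyde | CC(C)=CCc1cc(C=O)ccc1O[Si](C(C)C)(C(C)C)C(C)C
F2 | step 9 | [3-(3-methylbut-2-en-1-yl)-4-(triisopropylsilyloxy)phenyl]methanol | CC(C)=CCc1cc(CO)ccc1O[Si](C(C)C)(C(C)C)C(C)C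
F3 | step 9 | [4-(bromomethyl)-2-(3-methylbut-2-en-1-yl)phenoxy]triisopropylsilane | CC(C)=CCc1cc(CBr)ccc1O[Si](C(C)C)(C(C)C)C(C)C
F4 | step 9 | methyl 3-oxo-3-[4-(triisopropylsilyloxy)phenyl]propanoate | COC(=O)CC(=O)c1ccc(O[Si](C(C)C)(C(C)C)C(C)C)cc1
F5 | step 9 | methyl 2-{[3-(3-methylbut-2-en-1-yl)-4-(triisopropylsilyloxy)phenyl]methyl}-3-oxo-3-[4-(triisopropylsilyloxy)phenyl]propanoate (racemic) | COC(=O)C(Cc1ccc(O[Si](C(C)C)(C(C)C)C(C)C)c(CC=C(C)C)c1)C(=O)c1ccc(O[Si](C(C)C)(C(C)C)C(C)C)cc1
F6 | step 9 | methyl (2R)-2-hydroxy-2-{[3-(3-methylbut-2-en-1-yl)-4-(triisopropylsilyloxy)phenyl]methyl}-3-oxo-3-[4-(triisopropylsilyloxy)phenyl]propanoate | COC(=O)[C@@](O)(Cc1ccc(O[Si](C(C)C)(C(C)C)C(C)C)c(CC=C(C)C)c1)C(=O)c1ccc(O[Si](C(C)C)(C(C)C)C(C)C)cc1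
F7 | step 9 | methyl (2R)-2-(methoxyacetoxy)-2-{[3-(3-methylbut-2-en-1-yl)-4-(triisopropylsilyloxy)phenyl]methyl}-3-oxo-3-[4-(triisopropylsilyloxy)phenyl]propanoate | COC(=O)[C@@](OC(=O)COC)(Cc1ccc(O[Si](C(C)C)(C(C)C)C(C)C)c(CC=C(C)C)c1)C(=O)c1ccc(O[Si](C(C)C)(C(C)C)C(C)C)cc1
F8 | step 7 | 1-tert-butyl 5-methyl (2Z)-2-methoxy-3-[4-(triisopropylsilyloxy)phenyl]pent-2-enedioate | CO/C(C(=O)OC(C)(C)C)=C(/CC(=O)OC)c1ccc(O[Si](C(C)C)(C(C)C)C(C)C)cc1
F9 | step 7 | 1-tert-butyl 5-methyl (2Z)-4-[(dimethylamino)methyl]-2-methoxy-3-[4-(triisopropylsilyloxy)phenyl]pent-2-enedioate (racemic) | CO/C(C(=O)OC(C)(C)C)=C(/C(CN(C)C)C(=O)OC)c1ccc(O[Si](C(C)C)(C(C)C)C(C)C)cc1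
F10 | step 1 | 1-iodo-4-(prop-2-en-1-yloxy)benzene | C=CCOc1ccc(I)cc1
F11 | step 1 | 4-iodo-2-(prop-2-en-1-yl)phenol | C=CCc1cc(I)ccc1O
A1 | direct plan | (2S,5S)-2-tert-butyl-5-[4-(tert-butyldimethylsilyloxy)-3-(3-methylbut-2-en-1-yl)benzyl]-1,3-dioxolan-4-one | O=C1O[C@@H](C(C)(C)C)O[C@H]1Cc1ccc(O[Si](C)(C)C(C)(C)C)c(CC=C(C)C)c1
A2 | direct plan | (1R,5S)-4-methoxy-1-[4-(tert-butyldimethylsilyloxy)-3-(3-methylbut-2-en-1-yl)benzyl]-5-[4-(tert-butyldimethylsilyloxy)phenyl]-2,6-dioxabicyclo[3.2.0]heptane-3,7-dione | O=C1O[C@]2(c3ccc(O[Si](C)(C)C(C)(C)C)cc3)[C@@]1(Cc4ccc(O[Si](C)(C)C(C)(C)C)c(CC=C(C)C)c4)OC(=O)C2OC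
A3 | direct plan | methyl (2R)-2-[4-(tert-butyldimethylsilyloxy)-3-(3-methylbut-2-en-1-yl)benzyl]-3-[4-(tert-butyldimethylsilyloxy)phenyl]-4-methoxy-5-oxo-2,5-dihydrofuran-2-carboxylate | COC(=O)[C@]1(Cc2ccc(O[Si](C)(C)C(C)(C)C)c(CC=C(C)C)c2)OC(=O)C(OC)=C1c3ccc(O[Si](C)(C)C(C)(C)C)cc3
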